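- The flask held 1.5 M of electrophile, 1.35 M of nucleophile and 0.750 M of free base, closed and stirred, and I left it for you to read at 2.5 min.

| flask | electrophile | nucleophile | free base | remark | time |
|---|---|---|---|---|---|
| oak | 0.75 M | 1.35 M | 0.75 M | run made earlier |  |
| elm | 1.1 M | 1.35 M | 0.75 M | run made earlier |  |
| flask | 1.5 M | 1.35 M | 0.750 M |  | 2.5 min |

| run | time / s | electrophile / % | target / % |
|---|---|---|---|
| oak | 10.0 | 0 | 99.5 |
| oak | 15.0 | 0 | 100.0 |
| oak | 25.0 | 0.2 | 99.5 |
| oak | 40.0 | 0.4 | 98.8 |
| oak | 50.0 | 0.5 | 99.5 |
| oak | 80.0 | 0 | 99.2 |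
| oak | 90.0 | 0.4 | 99.0 |
| elm | 10.0 | 1.0 | 97.1 |
| elm | 15.0 | 1.1 | 96.3 |
| elm | 25.0 | 0.4 | 94.7 |
| elm | 40.0 | 0.8 | 90.8 |
| elm | 50.0 | 1.0 | 89.3 |
| elm | 80.0 | 0 | 85.9 |
| elm | 90.0 | 0 | 84.5 |

(scatter of a reading: 0.5 percentage points)

- the numbers in the tables scatter with a standard deviation of 0.5 percentage points
- the earlier runs do not show how much of nucleophile is bound; that part of a forecast is a guess
- I counted one nucleophile per electrophile and defined the ceiling C, the nucleophile charged over the electrophile charged: 90.0%. Nucleophile was the limiting reagent in this flask, with less charged than electrophile.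
- In the elm run, with more nucleophile than electrophile, the electrophile read 1.0% by 10.0 s, far sooner than your 2.5 min. Its target then fell to 84.5% by 90.0 s.
- So I expected this flask to stop at or under C, with at least 10.0% of the electrophile standing unused and the target slowly falling. I asked you to leave the nucleophile charge alone, since C follows it.

* part of the electrophile that has reacted at 2.5 min
* share of the unused nucleophile that is free and not bound as protonated nucleophile, at 2.5 min

- The forecast said 80% (73% to 88%) for c and 3% (0.5% to 15%) for the free share: “Leftover electrophile scavenges released nucleophile”.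

    acid set free + target → side product (k = 0.0170 M⁻¹ s⁻¹)
    nucleophile + acid set free ⇌ protonated nucleophile, settled at all times (K = 11.0 M⁻¹)
    acid set free + free base ⇌ salt of the base, settled at all times (K = 1500 M⁻¹)
    electrophile + nucleophile → acid set free + target (k = 2.50 M⁻¹ s⁻¹)

- This flask gave 90.0% for c, which is C of 90.0% and above the forecast's high end, and 58.8% for the free share. A neighbouring flask, changed to 0.54 M of nucleophile, had a ceiling of 36.0%. It gave 36.0% for c, and its electrophile stood at 64.0%.

The data are calculated for an exercise; noise was put on by code.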